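**Retrosynthetic overview**
1. Feature: in the cyclohexene ring C13–C14(Me)=C15–C16–C17–C22 of the cis-decalin, H13 (on the carbon carrying the C11–C12 tether) and the fusion hydrogens H22 and H17 lie on one face. The C14=C15 bond sits across the ring from the C17–C22 fusion bond. This is the signature of an endo [4+2] addition of an E-1-alkyl-2-methylbutadiene to a cyclic cis-enedione.
2. Key disconnection: C13–C22 and C16–C17, leading back to the left-half diene 15 and symmetric 1,4-benzoquinone 16, with a chiral boron Lewis acid choosing the diene face.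
3. After the union the two quinone carbonyls are told apart by crowding. C18=O (open) goes to the methylene, then convex-face hydration gives C(Me)OH. C21=O (beside the tether) goes to the methylene, then hydromethylation gives CMe2.
4. Diene 15 comes from lactone 10 (DIBAL-H, two Wittig reactions, silylation). Lactone 10 comes in one cascade from bis-epoxy ester 8, which is farnesyl acetate 1 after double asymmetric epoxidation and a two-carbon enolate extension.
5. Ring order: oxepane and cyclohexane form together in step 5 (with a sacrificial δ-lactone ring), then the cyclohexene ring in step 10. The last carbocycle is the quinone ring itself.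

Key step: step 10

Atom labels (used for all compounds): the oxepane is O–C1(Me2)–C2–C3–C4–C5(Me)–C6. The cyclohexane is C5–C6–C7–C8–C9–C10. The tether is C11–C12. The cyclohexene is C13–C14(Me)=C15–C16–C17–C22. The second decalin ring is C17–C18–C19–C20–C21–C22. The target is 2S,5S,6S,9S,10S,13S,17S,18S,22R.
Assumption 1: the L-fructose-derived antipode of the Shi ketone (made from L-sorbose by the usual sequence) is taken as available, because the (S)-configured epoxides are needed.
Assumption 2: the (S)-diphenylprolinol-derived oxazaborolidinium salt is taken to give the 13S,17S,22R triad. If the first run shows the opposite sense, the commercial (R)-antipode is used and nothing else changes.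

Step 1
Reactants: 1 (2E,6E)-farnesyl acetate
Product: 2 (2S,5S,6S)-bis-epoxy farnesyl acetate (oxiranes at C1–C2 and C5–C6; E-C9=C10 retained)
Conditions: ent-Shi ketone (30 mol %), Oxone, K2CO3, Bu4NHSO4 (cat.), MeCN/DMM–aq. borate/EDTA buffer (pH 10.5), 0 °C
Reagents that add atoms: potassium peroxymonosulfate (Oxone), [K+].[O-]S(=O)(=O)OO
Why: Shi asymmetric epoxidation: the chiral dioxirane reaches the two electron-rich trisubstituted alkenes through the spiro transition state and, in the L-fructose series, should deliver oxygen to the faces that give 2S and 5S,6S, whereas the C9=C10 alkene is switched off inductively by the allylic acetate.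

Step 2
Reactants: 2 (2S,5S,6S)-bis-epoxy farnesyl acetate
Product: 3 (2S,5S,6S)-bis-epoxy farnesol
Conditions: K2CO3 (cat.), MeOH, 0 °C
Reagents that add atoms: none
Why: Base-catalysed transesterification (Zemplén-type methanolysis) frees the primary allylic alcohol under conditions too mild to open trisubstituted epoxides.

Step 3
Reactants: 3 (2S,5S,6S)-bis-epoxy farnesol
Product: 5 (2S,5S,6S)-bis-epoxy farnesyl bromide, via allylic mesylate 4 (not isolated)
Conditions: MsCl, Et3N, THF, −40 °C; then LiBr, THF, −40 → 0 °C
Reagents that add atoms: methanesulfonyl chloride (atoms only in 4), CS(=O)(=O)Cl; lithium bromide, [Li+].[Br-]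
Why: Mesylation and in situ SN2 displacement by bromide (Finkelstein-type) act only on the primary allylic alcohol, stay non-acidic for the epoxides and keep the E-geometry because no allyl cation is formed.

Step 4
Reactants: 5 (2S,5S,6S)-bis-epoxy farnesyl bromide; 6 tert-butyl acetate
Product: 8 tert-butyl (4E,8S,9S,12S)-8,9:12,13-diepoxy-5,9,13-trimethyltetradec-4-enoate, via lithium enolate 7 (not isolated)
Conditions: 6, LDA, THF, −78 °C; then 5, −78 → −20 °C
Reagents that add atoms: lithium diisopropylamide (Li only in 7), [Li+].CC(C)[N-]C(C)C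
Why: SN2 alkylation of a preformed ester lithium enolate with a primary allylic bromide is fast at low temperature, where trisubstituted epoxides are inert to the enolate, and it brings in C12 and C13 together with the carbonyl oxygen that will end the cascade.

Step 5
Reactants: 8 tert-butyl bis-epoxy enoate
Product: 10 tricyclic hydroxy lactone (oxepane/cyclohexane/δ-lactone; both fusions trans; free C2–OH), via C2-O-trimethylsilyl lactone 9 (not isolated)
Conditions: TMSOTf, 2,6-di-tert-butyl-4-methylpyridine, CH2Cl2 (dilute), −78 °C; then 1 M HCl, THF, 0 °C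
Reagents that add atoms: trimethylsilyl triflate (Me3Si only in 9), C[Si](C)(C)OS(=O)(=O)C(F)(F)F
Why: Epoxide-opening cation–olefin cascade (tandem endo-oxacyclisation/carbacyclisation of a 1,5-diepoxide, ended like a polyene lactonisation): silylation of the terminal oxirane lets the C5–C6 oxirane oxygen attack tertiary C1, the bicyclic epoxonium ion is opened at tertiary C5 with inversion by C10 of the E-alkene in a chair array, and the C9 cation is captured anti by the ester carbonyl with loss of isobutene, so that C2 and C6 keep their C–O configuration while C5, C10 and C9 follow from the epoxide and alkene geometries (axial C5-methyl, equatorial C10 chain, equatorial C9–O).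

Step 6
Reactants: 10 tricyclic hydroxy lactone
Product: 11 lactol (C13 hemiacetal, anomer mixture)
Conditions: DIBAL-H (2.2 equiv), CH2Cl2, −78 °C; Rochelle salt
Reagents that add atoms: none
Why: Partial reduction of a lactone with DIBAL-H stops at the aluminium hemiacetal, which is stable at −78 °C, one extra equivalent being taken up by the free C2 hydroxyl.

Step 7
Reactants: 11 lactol; 12 2-(triphenylphosphoranylidene)propanal
Product: 13 (E)-enal diol (C12–C13H=C14(Me)–CHO; free C2–OH and C9–OH)
Conditions: 12, toluene, 90 °C
Reagents that add atoms: none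
Why: Wittig olefination of the open hydroxy-aldehyde tautomer of the lactol with a stabilised, α-branched ylide should give the E-trisubstituted enal, the product-like transition state placing C12 trans to the formyl group, and it frees the C9 carbinol.

Step 8
Reactants: 13 (E)-enal diol
Product: 14 E-diene diol (C13H=C14(Me)–C15H=C16H2)
Conditions: Ph3PCH3Br, KOtBu, THF, 0 °C
Reagents that add atoms: methyltriphenylphosphonium bromide, C[P+](c1ccccc1)(c1ccccc1)c1ccccc1.[Br-]
Why: Wittig methylenation attacks the enal carbonyl in 1,2-fashion, leaves the E-C13=C14 bond untouched and tolerates the two hindered hydroxyl groups, which the ylide is not basic enough to deprotonate to any extent.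

Step 9
Reactants: 14 E-diene diol
Product: 15 bis-TES E-diene (C2–OTES, C9–OTES)
Conditions: TESOTf, 2,6-lutidine, CH2Cl2, −78 → 0 °C
Reagents that add atoms: triethylsilyl triflate, CC[Si](CC)(CC)OS(=O)(=O)C(F)(F)F
Why: A silyl triflate with a hindered pyridine base silylates even the tertiary C9 and the neopentyl C2 hydroxyl groups at low temperature without protonating the diene.

Step 10
Reactants: 15 bis-TES E-diene; 16 1,4-benzoquinone
Product: 17 cis-fused enedione adduct (13S,17S,22R; H13, H17 and H22 all cis; C18=O, C19=C20, C21=O)
Conditions: 16 (excess), oxazaborolidinium triflimide from (S)-α,α-diphenylprolinol/o-tolylboronic acid (20 mol %) and Tf2NH (18 mol %), CH2Cl2, −78 °C; used crude in step 11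
Reagents that add atoms: none
Why: The s-cis diene C13=C14–C15=C16 adds suprafacially, in a concerted but asynchronous Lewis-acid-accelerated [4π+2π] process, to one C=C of the boron-bound quinone and forms C13–C22 and C16–C17; the closest known type is the oxazaborolidinium-catalysed enantioselective Diels–Alder reaction of 1,4-quinones with alkyl-substituted dienes. One ring is closed, the cyclohexene C13–C14=C15–C16–C17–C22, by intermolecular six-centre [4+2] closure, and the second decalin ring is the quinone ring itself. C17 and C22 come out cis because addition to the cyclic Z-enedione is suprafacial, and C13 comes out with its tether cis to both carbonyl-bearing bonds because the tether holds the outside (E) position of the diene while the carbonyls lie endo under it. The sense of this triad relative to the remote left-half centres is set by the catalyst, which covers one face of the complexed C=C and polarises it so that the unhindered C16H2 terminus (favoured by the C13 alkyl group and by size, opposed only by the weaker pull of the C14 methyl) bonds ahead to the carbon β to the bound carbonyl; face shielding and this orientation together single out one of the two endo diastereomers. No constitutional regiochemistry arises because 16 is symmetric; mono-addition is secured by excess 16 and by the greater crowding of the adduct enedione, the silyl ethers are protected by the low temperature and the absence of free acid, and the E-geometry fixed in step 7 secures both the s-cis population and the C13/C22 relation.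

Step 11
Reactants: 17 cis-fused enedione adduct
Product: 18 cis-decalin-1,4-dione (C18=O, C21=O; C19 and C20 now CH2)
Conditions: Zn dust, AcOH, THF, 0 °C, short contact
Reagents that add atoms: none
Why: Dissolving-metal conjugate reduction: zinc transfers two electrons only to the low-lying ene-dione π system, acetic acid protonates at C19 and C20, the isolated C14=C15 alkene is inert, and the short, cold, weakly acidic treatment should leave the cis fusion and the hindered silyl ethers intact while closing the path to the hydroquinone.

Step 12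
Reactants: 18 cis-decalin-1,4-dione
Product: 19 C18-methylene C21-ketone
Conditions: Tebbe reagent (1.1 equiv), pyridine, THF/toluene, −40 → 0 °C
Reagents that add atoms: Tebbe reagent (Cp drawn η1), Cl[Ti](C[Al](C)C)(C1C=CC=C1)C1C=CC=C1
Why: Tebbe methylenation through the titanium methylidene and an oxatitanacyclobutane is non-basic, so C17 and C22 should not epimerise, and the bulky carbene should pick the C18 carbonyl, whose neighbour C17 adjoins only the C16 methylene, over the C21 carbonyl, which is crowded by the C13 tether on the concave face.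

Step 13
Reactants: 19 C18-methylene C21-ketone
Product: 21 (18S)-C18 methyl carbinol C21-ketone (OH cis to H17), via tertiary hydroperoxide 20 (not isolated)
Conditions: Mn(dpm)3 (cat.), PhSiH3, O2 (1 atm), i-PrOH/CH2Cl2, 0 °C; then PPh3
Reagents that add atoms: dioxygen, O=O
Why: Mukaiyama hydration (metal-hydride hydrogen-atom transfer, then O2 capture): the hydride adds H to the exposed CH2 of the 1,1-disubstituted alkene faster than to the trisubstituted C14=C15 bond, and the tertiary C18 radical should take up O2 on the convex face marked by H17 and H22 because ring A covers the other face, which sets 18S.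

Step 14
Reactants: 21 C18 methyl carbinol C21-ketone
Product: 22 C21-methylene C18-carbinol
Conditions: Tebbe reagent (excess), pyridine, THF/toluene, 0 °C → rt
Reagents that add atoms: Tebbe reagent (Cp drawn η1), Cl[Ti](C[Al](C)C)(C1C=CC=C1)C1C=CC=C1
Why: The same non-basic Tebbe methylenation is reactive enough for hindered, enolisable ketones, reaches C21 from the convex face and removes the last carbonyl that could epimerise C22, the first equivalent of reagent being spent on the free carbinol.

Step 15
Reactants: 22 C21-methylene C18-carbinol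
Product: 24 2,9-bis-O-TES derivative of the target (C21 now CMe2), via N-alkyl sulfonylhydrazide 23 (not isolated)
Conditions: aq. HCHO, n-C8H17SO2NHNH2, THF; then 22, Fe(acac)3 (30 mol %), PhSiH3, MeOH/THF, rt; then MeOH, 60 °C
Reagents that add atoms: formaldehyde, C=O; octane-1-sulfonohydrazide (atoms only in 23), CCCCCCCCS(=O)(=O)NN
Why: Iron-hydride hydrogen-atom-transfer hydromethylation: H adds to the exposed CH2 terminus of the 1,1-disubstituted alkene in preference to the trisubstituted ring alkene, the tertiary C21 radical adds to the small formaldehyde sulfonylhydrazone, and warming expels sulfinate and N2 from 23 so that the new CH2 becomes the second methyl group, no stereocentre being left at C21 in 24.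

Step 16
Reactants: 24 2,9-bis-O-TES derivative of the target
Product: 25 target
Conditions: HF·pyridine, pyridine, THF, 0 °C → rt
Reagents that add atoms: none
Why: Fluoride-driven cleavage of the two triethylsilyl ethers under pyridine-buffered conditions is mild enough for the three carbinols and the trisubstituted alkene and touches no stereocentre.

**Compound list**
1 | (2E,6E)-farnesyl acetate | CC(C)=CCC/C(C)=C/CC/C(C)=C/COC(C)=O | starting material
2 | (2S,5S,6S)-bis-epoxy farnesyl acetate | CC1(C)O[C@H]1CC[C@]1(C)O[C@H]1CC/C(C)=C/COC(C)=O | intermediate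
3 | (2S,5S,6S)-bis-epoxy farnesol | CC1(C)O[C@H]1CC[C@]1(C)O[C@H]1CC/C(C)=C/CO | intermediate
4 | allylic mesylate of 3 | CC1(C)O[C@H]1CC[C@]1(C)O[C@H]1CC/C(C)=C/COS(C)(=O)=O | intermediate
5 | (2S,5S,6S)-bis-epoxy farnesyl bromide | CC1(C)O[C@H]1CC[C@]1(C)O[C@H]1CC/C(C)=C/CBr | intermediate
6 | tert-butyl acetate | CC(=O)OC(C)(C)C | starting material
7 | lithium enolate of tert-butyl acetate | [Li+].C=C([O-])OC(C)(C)C | intermediate
8 | tert-butyl (4E,8S,9S,12S)-8,9:12,13-diepoxy-5,9,13-trimethyltetradec-4-enoate | CC1(C)O[C@H]1CC[C@]1(C)O[C@H]1CC/C(C)=C/CCC(=O)OC(C)(C)C | intermediate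
9 | C2-O-trimethylsilyl tricyclic lactone | O=C1CC[C@H]2[C@]3(C)CC[C@H](O[Si](C)(C)C)C(C)(C)O[C@H]3CC[C@]2(C)O1 | intermediate
10 | tricyclic hydroxy lactone | O=C1CC[C@H]2[C@]3(C)CC[C@H](O)C(C)(C)O[C@H]3CC[C@]2(C)O1 | intermediate
11 | lactol (C13 anomers) | OC1CC[C@H]2[C@]3(C)CC[C@H](O)C(C)(C)O[C@H]3CC[C@]2(C)O1 | intermediate
12 | 2-(triphenylphosphoranylidene)propanal | CC(C=O)=P(c1ccccc1)(c1ccccc1)c1ccccc1 | starting material
13 | (E)-enal diol | O=C/C(C)=C/CC[C@H]1[C@]3(C)CC[C@H](O)C(C)(C)O[C@H]3CC[C@]1(C)O | intermediate
14 | E-diene diol | C=C/C(C)=C/CC[C@H]1[C@]3(C)CC[C@H](O)C(C)(C)O[C@H]3CC[C@]1(C)O | intermediate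
15 | bis-TES E-diene (key-step precursor) | C=C/C(C)=C/CC[C@H]1[C@]3(C)CC[C@H](O[Si](CC)(CC)CC)C(C)(C)O[C@H]3CC[C@]1(C)O[Si](CC)(CC)CC | intermediate
16 | 1,4-benzoquinone | O=C1C=CC(=O)C=C1 | starting material
17 | cis-fused enedione adduct (13S,17S,22R) | CC1=CC[C@H]2[C@@H]([C@@H]1CC[C@H]1[C@]3(C)CC[C@H](O[Si](CC)(CC)CC)C(C)(C)O[C@H]3CC[C@]1(C)O[Si](CC)(CC)CC)C(=O)C=CC2=O | intermediate
18 | cis-decalin-1,4-dione | CC1=CC[C@H]2[C@@H]([C@@H]1CC[C@H]1[C@]3(C)CC[C@H](O[Si](CC)(CC)CC)C(C)(C)O[C@H]3CC[C@]1(C)O[Si](CC)(CC)CC)C(=O)CCC2=O | intermediate
19 | C18-methylene C21-ketone | CC1=CC[C@H]2[C@@H]([C@@H]1CC[C@H]1[C@]3(C)CC[C@H](O[Si](CC)(CC)CC)C(C)(C)O[C@H]3CC[C@]1(C)O[Si](CC)(CC)CC)C(=O)CCC2=C | intermediate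
20 | C18 tertiary hydroperoxide | CC1=CC[C@H]2[C@@H]([C@@H]1CC[C@H]1[C@]3(C)CC[C@H](O[Si](CC)(CC)CC)C(C)(C)O[C@H]3CC[C@]1(C)O[Si](CC)(CC)CC)C(=O)CC[C@]2(C)OO | intermediate
21 | (18S)-C18 methyl carbinol C21-ketone | CC1=CC[C@H]2[C@@H]([C@@H]1CC[C@H]1[C@]3(C)CC[C@H](O[Si](CC)(CC)CC)C(C)(C)O[C@H]3CC[C@]1(C)O[Si](CC)(CC)CC)C(=O)CC[C@]2(C)O | intermediate
22 | C21-methylene C18-carbinol | CC1=CC[C@H]2[C@@H]([C@@H]1CC[C@H]1[C@]3(C)CC[C@H](O[Si](CC)(CC)CC)C(C)(C)O[C@H]3CC[C@]1(C)O[Si](CC)(CC)CC)C(=C)CC[C@]2(C)O | intermediate
23 | N-alkyl octylsulfonylhydrazide (C21 configuration immaterial) | CC1=CC[C@H]2[C@@H]([C@@H]1CC[C@H]1[C@]3(C)CC[C@H](O[Si](CC)(CC)CC)C(C)(C)O[C@H]3CC[C@]1(C)O[Si](CC)(CC)CC)C(C)(CNNS(=O)(=O)CCCCCCCC)CC[C@]2(C)O | intermediate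
24 | 2,9-bis-O-TES derivative of the target | CC1=CC[C@H]2[C@@H]([C@@H]1CC[C@H]1[C@]3(C)CC[C@H](O[Si](CC)(CC)CC)C(C)(C)O[C@H]3CC[C@]1(C)O[Si](CC)(CC)CC)C(C)(C)CC[C@]2(C)O | intermediate
25 | target | CC1=CC[C@H]2[C@@H]([C@@H]1CC[C@H]1[C@]3(C)CC[C@H](O)C(C)(C)O[C@H]3CC[C@]1(C)O)C(C)(C)CC[C@]2(C)O | target

**Total step count:** 16. **Longest linear sequence:** 16 steps (1 → 25). Compounds 6, 12 and 16 enter as purchased.

**Steps most likely to fail**

Step 10 (key cycloaddition).
- What may go wrong: the alkyl group at C13 and the methyl group at C14 polarise the diene in opposite senses. The catalyst-bound quinone may therefore distinguish poorly between the two endo orientations, which would appear as poor selection of the diene face. The adduct may also enolise towards the hydroquinone on handling.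
- Fallback: stereocontrol is taken from the catalyst and handed to a separation that uses the resident left-half centres. Setting out from 15 and 16, the cycloaddition is run without any chiral promoter (toluene, 40 °C). This should give 17 together with the endo adduct of the other diene face, the (13R,17R,22S)-enedione F1. The crude pair is reduced at once with Zn/AcOH as in step 11 to 18 and the (13R,17R,22S)-cis-dione F2. These no longer enolise to an arene, are diastereomers, and are parted by preparative chromatography. The route is rejoined at 18.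

Step 15 (hydromethylation).
- What may go wrong: the crowded C21 radical may be slow to capture the hydrazone. It could then be reduced, or the alkene could migrate into the ring by reversible hydrogen-atom transfer. Competing hydrogen-atom transfer to the C14=C15 bond is also possible.
- Fallback: the second methyl group is built by polar chemistry from an aldehyde. Setting out from 22, 9-BBN (selective for the 1,1-disubstituted alkene) gives the organoborane F3, and alkaline H2O2 gives the primary alcohol F4. Dess–Martin periodinane gives the aldehyde F5. KOtBu/MeI alkylates its enolate at C21 to the α-methyl aldehyde F6, whose C21 configuration does not matter. TsNHNH2 gives the tosylhydrazone F7. Reduction with catecholborane followed by NaOAc·3H2O turns the formyl carbon into CH3. The route is rejoined at 24.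

Step 5 (cascade).
- What may go wrong: the C9 cation may lose a proton faster than the ester carbonyl captures it, or the ester may be cleaved early. Either would end the cascade at an alkene instead of the lactone.
- Fallback: ring formation and C9–O bond formation are separated. Setting out from 8, a Lewis acid that leaves no silyl group (MeAlCl2 or BF3·OEt2, CH2Cl2, −78 °C) is used only to build the oxepane and the cyclohexane. This gives the bicyclic alkene ester F8, drawn as the C9 exocyclic isomer with the endocyclic isomers carried along. Trifluoroacetic acid (CH2Cl2, 0 °C) then removes the tert-butyl group and protonates every alkene isomer to the same C9 cation. The equatorial carboxyl chain captures this cation opposite the axial C5 methyl (protolactonisation). The route is rejoined at 10.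

**Further compounds**
F1 | step 10 | (13R,17R,22S)-endo enedione adduct | CC1=CC[C@@H]2[C@H]([C@H]1CC[C@H]1[C@]3(C)CC[C@H](O[Si](CC)(CC)CC)C(C)(C)O[C@H]3CC[C@]1(C)O[Si](CC)(CC)CC)C(=O)C=CC2=O
F2 | step 10 | (13R,17R,22S)-cis-decalin-1,4-dione | CC1=CC[C@@H]2[C@H]([C@H]1CC[C@H]1[C@]3(C)CC[C@H](O[Si](CC)(CC)CC)C(C)(C)O[C@H]3CC[C@]1(C)O[Si](CC)(CC)CC)C(=O)CCC2=O
F3 | step 15 | C21–CH2–(9-BBN) organoborane | CC1=CC[C@H]2[C@@H]([C@@H]1CC[C@H]1[C@]3(C)CC[C@H](O[Si](CC)(CC)CC)C(C)(C)O[C@H]3CC[C@]1(C)O[Si](CC)(CC)CC)C(CB4C5CCCC4CCC5)CC[C@]2(C)O
F4 | step 15 | C21 hydroxymethyl compound | CC1=CC[C@H]2[C@@H]([C@@H]1CC[C@H]1[C@]3(C)CC[C@H](O[Si](CC)(CC)CC)C(C)(C)O[C@H]3CC[C@]1(C)O[Si](CC)(CC)CC)C(CO)CC[C@]2(C)O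
F5 | step 15 | C21 carbaldehyde | CC1=CC[C@H]2[C@@H]([C@@H]1CC[C@H]1[C@]3(C)CC[C@H](O[Si](CC)(CC)CC)C(C)(C)O[C@H]3CC[C@]1(C)O[Si](CC)(CC)CC)C(C=O)CC[C@]2(C)O
F6 | step 15 | C21 methyl carbaldehyde | CC1=CC[C@H]2[C@@H]([C@@H]1CC[C@H]1[C@]3(C)CC[C@H](O[Si](CC)(CC)CC)C(C)(C)O[C@H]3CC[C@]1(C)O[Si](CC)(CC)CC)C(C)(C=O)CC[C@]2(C)O
F7 | step 15 | tosylhydrazone of F6 | CC1=CC[C@H]2[C@@H]([C@@H]1CC[C@H]1[C@]3(C)CC[C@H](O[Si](CC)(CC)CC)C(C)(C)O[C@H]3CC[C@]1(C)O[Si](CC)(CC)CC)C(C)(C=NNS(=O)(=O)c4ccc(C)cc4)CC[C@]2(C)O
F8 | step 5 | bicyclic C9-methylene tert-butyl ester | CC(C)(C)OC(=O)CC[C@H]1[C@]3(C)CC[C@H](O)C(C)(C)O[C@H]3CCC1=C
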